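Everything rests on opening the benzene ring at its C1–C6 bond (ester carbon to icosyl-bearing carbon), which unfolds it to methyl 3,5,7-trioxoheptacosanoate. The key step exploits the ring's meta-placed oxygens on C2 and C4, the CO2Me on C1 and the C20 chain on C6, the imprint of an aldol between chain C2 and the C7 ketone. In one pot a diketo-dioxinone is thermally unmasked to an acylketene, trapped by methanol, cyclised and aromatised. That precursor, a dioxinone bearing a 2,4-dioxotetracosyl side chain, comes from two enolate acylations; selective 4-O-methylation completes the target.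

Key step: step 4

Remark: LiN(SiMe3)2 and LiN(i-Pr)2 are taken as bought solutions. The target has no stereocentre; the only sp3 centres that arise (two, in the transient aldol carbinol of step 4) are erased on aromatisation, so nothing stereochemical needs control.

Step 1
Reactants: 1 2,2,6-trimethyl-4H-1,3-dioxin-4-one; 2 acetyl chloride
Product: 4 2,2-dimethyl-6-(2-oxopropyl)-4H-1,3-dioxin-4-one, via lithium dienolate 3 (not isolated)
Conditions: 1 (2.0 equiv), LiN(SiMe3)2 (2.0 equiv), THF, −78 °C, 1 h; then 2 (1.0 equiv), −78 °C; 1 M HCl work-up
Reagents that add atoms: acetyl chloride (compound 2), CC(Cl)=O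
Why: Kinetic deprotonation of the 6-methyl group gives the extended dienolate 3, which should undergo γ-selective C-acylation (vinylogous Claisen-type acylation) by the acid chloride; since 4 is more acidic than 1, a twofold excess of 3 is used so that half of it acts as the base.

Step 2
Reactants: 5 henicosanoic acid; 6 N,O-dimethylhydroxylamine hydrochloride
Product: 8 N-methoxy-N-methylhenicosanamide, via henicosanoyl chloride 7 (not isolated)
Conditions: (COCl)2 (1.2 equiv), DMF (cat.), CH2Cl2, 0 °C to rt; evaporate; then 6, K2CO3, CH2Cl2/H2O, 0 °C to rt
Reagents that add atoms: N,O-dimethylhydroxylamine hydrochloride (compound 6), CNOC.Cl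
Why: Vilsmeier-catalysed formation of the acid chloride followed by Schotten–Baumann N-acylation is a standard Weinreb amide synthesis, and the saturated chain carries nothing that could interfere.

Step 3
Reactants: 4 2,2-dimethyl-6-(2-oxopropyl)-4H-1,3-dioxin-4-one; 8 N-methoxy-N-methylhenicosanamide
Product: 10 2,2-dimethyl-6-(2,4-dioxotetracosyl)-4H-1,3-dioxin-4-one, via dilithium dianion 9 (not isolated)
Conditions: 4 (1.5 equiv), LiN(i-Pr)2 (3.1 equiv), THF, −78 °C, 1 h; then 8 (1.0 equiv, added as a THF solution), −78 to −20 °C; 1 M HCl to pH 3
Reagents that add atoms: none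
Why: Double deprotonation gives dianion 9, whose last-formed terminal carbanion should be acylated regioselectively in a crossed Claisen condensation of the β-keto ester dianion type, and the Weinreb amide transfers its acyl group only once because the new ketone is not released until the acidic work-up, which also prevents proton quenching of 9 by the product.

Step 4
Reactants: 10 2,2-dimethyl-6-(2,4-dioxotetracosyl)-4H-1,3-dioxin-4-one; 11 methanol
Product: 15 methyl 2,4-dihydroxy-6-icosylbenzoate, via acylketene 12 (not isolated), via trioxo ester 13 (not isolated), via aldol carbinol 14 (not isolated)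
Conditions: 11 (10 equiv), PhMe, 110 °C, sealed tube; cool, then Cs2CO3 (1.5 equiv), MeOH/PhMe, rt; then HCl (1.25 M in MeOH), rt
Reagents that add atoms: methanol (compound 11), CO
Why: Heating the dioxinone ring of 10 triggers a retro-hetero-Diels–Alder loss of acetone to acylketene 12, which methanol should capture as the open-chain methyl 3,5,7-trioxoheptacosanoate 13. Carbonate then forms the enolate at C2 (flanked by the ester and the C3 ketone), which adds to the C7 ketone, making the C2–C7 bond and closing the six-membered carbocycle of carbinol 14 in a 6-(enolendo)-exo-trig aldol; acid-promoted loss of water and enolisation of the C3 and C5 carbonyls then give the benzene ring of 15, the only ring of the target. The closest known reaction type is the biomimetic aldol cyclisation and aromatisation of 3,5,7-triketo esters, released from diketo-dioxinones by alcohol trapping, to resorcylates. No stereocentre is retained, because both sp3 centres of 14 become aromatic carbons. The step needs the C2-to-C7 aldol to win over C6-to-C1 Claisen closure (acylphloroglucinol), C8-to-C3 aldol and O-cyclisation to a 4-hydroxy-2-pyrone; this is secured because the C7 ketone is far more electrophilic than the methyl ester under carbonate at room temperature, C8–H is only singly activated, excess methanol intercepts the ketene before an enol oxygen can, and irreversible aromatisation drains the reversible aldol equilibrium.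

Step 5
Reactants: 15 methyl 2,4-dihydroxy-6-icosylbenzoate; 16 iodomethane
Product: 17 methyl 2-hydroxy-6-icosyl-4-methoxybenzoate (CNP0075630.0)
Conditions: 16 (1.1 equiv), K2CO3 (1.2 equiv), acetone, 40 °C
Reagents that add atoms: iodomethane (compound 16), CI
Why: In this Williamson etherification the 2-hydroxyl is held in a hydrogen bond to the ester carbonyl and is less acidic and less nucleophilic, so with about one equivalent of base and MeI only the 4-phenoxide, para to the ester, should be methylated.

Compound list
1 | 2,2,6-trimethyl-4H-1,3-dioxin-4-one | CC1=CC(=O)OC(C)(C)O1 | starting material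
2 | acetyl chloride | CC(Cl)=O | starting material
3 | lithium 2,2-dimethyl-6-methylidene-6H-1,3-dioxin-4-olate (lithium dienolate of 1) | C=C1C=C(O[Li])OC(C)(C)O1 | intermediate
4 | 2,2-dimethyl-6-(2-oxopropyl)-4H-1,3-dioxin-4-one | CC(=O)CC1=CC(=O)OC(C)(C)O1 | intermediate
5 | henicosanoic acid | CCCCCCCCCCCCCCCCCCCCC(=O)O | starting material
6 | N,O-dimethylhydroxylamine hydrochloride | CNOC.Cl | starting material
7 | henicosanoyl chloride | CCCCCCCCCCCCCCCCCCCCC(=O)Cl | intermediate
8 | N-methoxy-N-methylhenicosanamide | CCCCCCCCCCCCCCCCCCCCC(=O)N(C)OC | intermediate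
9 | dilithium 2,2-dimethyl-6-(2-oxidoprop-2-en-1-ylidene)-6H-1,3-dioxin-4-olate (dianion of 4, drawn as the bis-enolate) | C=C(O[Li])C=C1C=C(O[Li])OC(C)(C)O1 | intermediate
10 | 2,2-dimethyl-6-(2,4-dioxotetracosyl)-4H-1,3-dioxin-4-one | CCCCCCCCCCCCCCCCCCCCC(=O)CC(=O)CC1=CC(=O)OC(C)(C)O1 | intermediate
11 | methanol | CO | starting material
12 | 3,5,7-trioxoheptacos-1-en-1-one (acylketene) | CCCCCCCCCCCCCCCCCCCCC(=O)CC(=O)CC(=O)C=C=O | intermediate
13 | methyl 3,5,7-trioxoheptacosanoate | CCCCCCCCCCCCCCCCCCCCC(=O)CC(=O)CC(=O)CC(=O)OC | intermediate
14 | methyl 2-hydroxy-2-icosyl-4,6-dioxocyclohexane-1-carboxylate (stereoisomer mixture, transient) | CCCCCCCCCCCCCCCCCCCCC1(O)CC(=O)CC(=O)C1C(=O)OC | intermediate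
15 | methyl 2,4-dihydroxy-6-icosylbenzoate | CCCCCCCCCCCCCCCCCCCCc1cc(O)cc(O)c1C(=O)OC | intermediate
16 | iodomethane | CI | starting material
17 | methyl 2-hydroxy-6-icosyl-4-methoxybenzoate (CNP0075630.0) | CCCCCCCCCCCCCCCCCCCCc1cc(OC)cc(O)c1C(=O)OC | target

Total step count: 5 steps.
Longest linear sequence: 4 steps (steps 1, 3, 4 and 5 from 1; equally steps 2, 3, 4 and 5 from 5).

Steps most likely to fail

Step 4. The acylketene may be captured by an internal enol oxygen before methanol reaches it (lactonisation to a pyranone), the open trioxo ester may fold through a different enolate, or dehydration of the carbinol may stall. The fallback sets out from 10 and aromatises while the dioxinone is still closed. Et3N in CH2Cl2 at rt should drive the vinylogous aldol of the dioxinone dienolate onto the C7 ketone and dehydration to 7-hydroxy-5-icosyl-2,2-dimethyl-4H-1,3-benzodioxin-4-one F1. In this sequence no free ketene and no open ester exist. NaOMe in MeOH/THF should then open the benzodioxinone by transesterification with loss of acetone, and the route is rejoined at 15.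

Step 3. Acyl transfer to the delocalised dianion may be sluggish at the low temperature that the dianion tolerates, made worse by the waxy amide leaving solution, with proton exchange returning 4. The fallback sets out from 8 and replaces the Claisen acylation by aldol addition and oxidation. i-Bu2AlH in THF at −78 °C should reduce the amide to henicosanal F2. Addition of F2 to dianion 9 (made from 4 as in step 3) at −78 °C should give the terminal aldol 6-(4-hydroxy-2-oxotetracosyl)-2,2-dimethyl-4H-1,3-dioxin-4-one F3, racemic, whose carbinol centre is removed at once. Oxidation of F3 with Dess–Martin periodinane in CH2Cl2 rejoins the route at 10.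

Step 1. O-acylation of the dienolate, double acylation or proton transfer from product to enolate may erode conversion. The fallback sets out from 1 and again trades acylation for aldol addition and oxidation. LiN(i-Pr)2 then Me3SiCl in THF at −78 °C should give the silyl dienol ether trimethyl[(2,2-dimethyl-6-methylidene-6H-1,3-dioxin-4-yl)oxy]silane F4. A vinylogous Mukaiyama aldol of F4 with acetaldehyde (BF3·OEt2, CH2Cl2, −78 °C) should give 6-(2-hydroxypropyl)-2,2-dimethyl-4H-1,3-dioxin-4-one F5, racemic. Dess–Martin oxidation of F5 in CH2Cl2 rejoins the route at 4.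

Further compounds
F1 | step 4 | 7-hydroxy-5-icosyl-2,2-dimethyl-4H-1,3-benzodioxin-4-one | CCCCCCCCCCCCCCCCCCCCc1cc(O)cc2OC(C)(C)OC(=O)c12
F2 | step 3 | henicosanal | CCCCCCCCCCCCCCCCCCCCC=O
F3 | step 3 | 6-(4-hydroxy-2-oxotetracosyl)-2,2-dimethyl-4H-1,3-dioxin-4-one (racemic) | CCCCCCCCCCCCCCCCCCCCC(O)CC(=O)CC1=CC(=O)OC(C)(C)O1
F4 | step 1 | trimethyl[(2,2-dimethyl-6-methylidene-6H-1,3-dioxin-4-yl)oxy]silane | C=C1C=C(O[Si](C)(C)C)OC(C)(C)O1
F5 | step 1 | 6-(2-hydroxypropyl)-2,2-dimethyl-4H-1,3-dioxin-4-one (racemic) | CC(O)CC1=CC(=O)OC(C)(C)O1
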